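Ring B (C5–C6=C7–C8(=O)–C9–C10, eremophilane numbering) is not made as a six-ring: C5, C6, C9 and C10 first form a cyclobutene fused cis to ring A, obtained by dichloroketene [2+2] cycloaddition to a cyclohexene anti to its C4 methyl. After the C8–C7–C11 chain is attached at C9 by carbonylative coupling, one amine-triggered cascade cleaves the strained C6–C9 bond (aza-Michael, retro-Mannich) and rejoins C6 to C7 (Mannich condensation). This formal two-carbon ring expansion exploits the enone whose C6 sits on quaternary C5: C6 is a non-enolisable neopentyl aldehyde equivalent, and the cis C5/C10 fusion is inherited from the four-ring. Chirality: catalytic allylboration (C3, C4), the bromoester (C11).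

Key step: step 9

Remark: atom labels C1–C11 follow eremophilane numbering of the target (ring A = C1–C5 and C10, ring B = C5–C10, C11 = side-chain stereocentre; target read as 3S,4R,5R,10R,11R, cis-fused, Z ester); compounds 1, 3, 7, 12 and 20 are taken as commercial.

Step 1
Reactants: 1 (E)-2-methylbut-2-en-1-ol
Product: 2 (E)-2-methylbut-2-en-1-ylboronic acid pinacol ester
Conditions: B2pin2, Pd(MeCN)4(BF4)2 (5 mol %), DMSO/MeOH, 50 °C
Reagents that add atoms: bis(pinacolato)diboron, CC1(C)OB(OC1(C)C)B1OC(C)(C)C(C)(C)O1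
Why: Pd-catalysed borylation of an allylic alcohol through a π-allyl-Pd intermediate should deliver boron to the unsubstituted terminus with the E (syn-methyl) geometry retained.

Step 2
Reactants: 2 (E)-2-methylbut-2-en-1-ylboronic acid pinacol ester; 3 pent-4-enal
Product: 4 (3R,4S)-2,3-dimethylocta-1,7-dien-4-ol
Conditions: (R)-TRIP (5 mol %; the antipode that leads to the 4S carbinol), toluene, −30 °C; aqueous work-up
Reagents that add atoms: none
Why: Chiral phosphoric acid-catalysed allylboration through a closed chair transition state, in which the E-boronate sets the anti OH/CH3 pair (later C3 and C4) and the catalyst fixes the aldehyde face.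

Step 3
Reactants: 4 (3R,4S)-2,3-dimethylocta-1,7-dien-4-ol
Product: 5 TBS ether of 4
Conditions: TBSCl, imidazole, DMF, rt
Reagents that add atoms: tert-butyldimethylsilyl chloride, CC(C)(C)[Si](C)(C)Cl
Why: Imidazole-promoted silylation of the secondary alcohol; the TBS ether should survive ZnCl2, Zn/NH4Cl, KHMDS, Pd(0) and amine/acetic acid in the later steps.

Step 4
Reactants: 5 TBS ether of 4
Product: 6 tert-butyl{[(1S,2R)-2,3-dimethylcyclohex-3-en-1-yl]oxy}dimethylsilane
Conditions: Grubbs II (3 mol %), CH2Cl2, 40 °C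
Reagents that add atoms: none
Why: Ring-closing metathesis of the monosubstituted and the 1,1-disubstituted alkene closes ring A with the trisubstituted C5=C10 bond, and the two stereocentres are not involved.

Step 5
Reactants: 6 tert-butyl{[(1S,2R)-2,3-dimethylcyclohex-3-en-1-yl]oxy}dimethylsilane; 7 trichloroacetyl chloride
Product: 9 3-(tert-butyldimethylsilyloxy)-8,8-dichloro-1,2-dimethylbicyclo[4.2.0]octan-7-one (all-cis), via dichloroketene 8 (not isolated)
Conditions: Zn–Cu, POCl3, Et2O, 0 °C to rt
Reagents that add atoms: none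
Why: Ketene–alkene [2+2] cycloaddition in which the carbonyl carbon of 8 bonds to the less substituted C10 and CCl2 to C5, the fusion is necessarily cis, and approach anti to the pseudoaxial C4 methyl (held axial by A1,2 strain with the C5 methyl) should place the C5 methyl and H-10 on the face of the C4 methyl and the C3 silyl ether.

Step 6
Reactants: 9 dichlorocyclobutanone
Product: 10 3-(tert-butyldimethylsilyloxy)-1,2-dimethylbicyclo[4.2.0]octan-7-one (all-cis)
Conditions: Zn, NH4Cl, MeOH, rt
Reagents that add atoms: none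
Why: Zinc-mediated reductive dechlorination of the α,α-dichloroketone under mildly acidic protic conditions touches no stereocentre, and the cis fusion is the stable one.

Step 7
Reactants: 10 cyclobutanone
Product: 11 3-(tert-butyldimethylsilyloxy)-1,2-dimethylbicyclo[4.2.0]oct-7-en-7-yl trifluoromethanesulfonate
Conditions: KHMDS, THF, −78 °C; then PhNTf2, −78 to 0 °C
Reagents that add atoms: N-phenylbis(trifluoromethanesulfonimide), O=S(=O)(N(c1ccccc1)S(=O)(=O)C(F)(F)F)C(F)(F)F
Why: Kinetic enolisation at the C6 methylene (the C10 methine is more substituted and its enolate would put the double bond at the ring fusion) followed by O-triflation of the enolate, a standard enol triflate synthesis.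

Step 8
Reactants: 11 cyclobutenyl triflate; 12 methyl (S)-3-bromo-2-methylpropanoate
Product: 14 methyl (2R)-4-[3-(tert-butyldimethylsilyloxy)-1,2-dimethylbicyclo[4.2.0]oct-7-en-7-yl]-2-methyl-4-oxobutanoate, via organozinc bromide 13 (not isolated)
Conditions: 12, Zn dust, I2 (5 mol %), DMA, 80 °C; then 11, Pd(PPh3)4 (5 mol %), CO (1 atm), THF, 40 °C
Reagents that add atoms: carbon monoxide, [C-]#[O+]
Why: Carbonylative Negishi coupling (oxidative addition of the enol triflate, CO insertion, transmetalation with the β-zincio ester) installs C8 and the C7–C11 chain at C9, and the C11 centre, β to zinc and never enolised, is carried over from 12.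

Step 9
Reactants: 14 acylcyclobutene
Product: 18 methyl (2R)-2-[(4aR,7S,8R,8aR)-7-(tert-butyldimethylsilyloxy)-8,8a-dimethyl-3-oxo-3,4,4a,5,6,7,8,8a-octahydronaphthalen-2-yl]propanoate, via pyrrolidine adduct 15 (not isolated), via keto-iminium acetate 16 (not isolated), via Mannich base 17 (not isolated)
Conditions: pyrrolidine (0.5 equiv), AcOH (0.5 equiv), MeCN, 50 °C
Reagents that add atoms: none
Why: Proposed new method: pyrrolidine should add in an aza-Michael sense to C6 of the strained 1-acylcyclobutene (15), the 2-aminocyclobutyl ketone should undergo strain-driven retro-Mannich cleavage of C6–C9 to the keto-iminium 16, and the C7 enol (or enamine) of the C8 ketone should reclose on the C6 iminium before β-elimination of pyrrolidine from 17 gives the C6=C7 enone, a net two-carbon ring expansion that is an isomerisation catalytic in amine. The closest known reaction types are the de Mayo retro-aldol and the retro-Mannich/Mannich cascade of vinylogous-amide photoadducts for the fragmentation, and the amine/acid-catalysed intramolecular aldol (Mannich) condensation for the closure; the thermal amine trigger on an acylcyclobutene is the untested element. Ring B is closed in a 6-(enolendo)-exo-trig mode, while the four-membered ring is opened and not closed. No new stereocentre survives (C6, C7 and C9 are transient), C5 and C10 keep the cis fusion fixed in the cyclobutane because only the C6–C9 bond is cleaved, and C11 is spared by the buffered, non-hydrolytic medium. The selectivity needed is regiochemical (C7 and not C9 as nucleophile, unsaturation only at C6=C7) and is secured because C6 on quaternary C5 cannot enolise and closure from C9 only regenerates the strained four-ring reversibly.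

Step 10
Reactants: 18 TBS-protected enone
Product: 19 methyl (2R)-2-[(4aR,7S,8R,8aR)-7-hydroxy-8,8a-dimethyl-3-oxo-3,4,4a,5,6,7,8,8a-octahydronaphthalen-2-yl]propanoate
Conditions: HF·pyridine, THF, 0 °C to rt
Reagents that add atoms: none
Why: Fluoride-mediated silyl ether cleavage under mildly acidic conditions that should leave the enone, the methyl ester and the C11 centre untouched.

Step 11
Reactants: 19 hydroxy enone; 20 angelic acid
Product: 22 CNP0323033.1, via angelic 2,4,6-trichlorobenzoic anhydride 21 (not isolated)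
Conditions: 20, 2,4,6-trichlorobenzoyl chloride, Et3N, toluene, rt; then 19, 80 °C (no DMAP)
Reagents that add atoms: none
Why: Yamaguchi-type mixed-anhydride esterification without nucleophilic catalyst, conditions under which the angeloyl group should transfer without Z to E isomerisation; the alcohol attacks the less hindered angeloyl carbonyl and C3 keeps its configuration (O-acylation).

Compound list
1 | (E)-2-methylbut-2-en-1-ol (tiglyl alcohol) | C/C=C(\C)CO | starting material
2 | 4,4,5,5-tetramethyl-2-[(E)-2-methylbut-2-en-1-yl]-1,3,2-dioxaborolane | C/C=C(\C)CB1OC(C)(C)C(C)(C)O1 | intermediate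
3 | pent-4-enal | C=CCCC=O | starting material
4 | (3R,4S)-2,3-dimethylocta-1,7-dien-4-ol (anti) | O[C@H]([C@H](C)C(C)=C)CCC=C | intermediate
5 | tert-butyl{[(3R,4S)-2,3-dimethylocta-1,7-dien-4-yl]oxy}dimethylsilane | CC(C)(C)[Si](C)(C)O[C@H]([C@H](C)C(C)=C)CCC=C | intermediate
6 | tert-butyl{[(1S,2R)-2,3-dimethylcyclohex-3-en-1-yl]oxy}dimethylsilane (OTBS and 2-methyl cis) | CC(C)(C)[Si](C)(C)O[C@H]1CCC=C(C)[C@H]1C | intermediate
7 | trichloroacetyl chloride | ClC(=O)C(Cl)(Cl)Cl | starting material
8 | dichloroketene | ClC(Cl)=C=O | intermediate (not isolated)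
9 | 3-(tert-butyldimethylsilyloxy)-8,8-dichloro-1,2-dimethylbicyclo[4.2.0]octan-7-one; cis-fused; OTBS, both methyls and H-6 on one face of the six-ring, four-ring on the other; C=O next to C6-H, CCl2 next to C1 | CC(C)(C)[Si](C)(C)O[C@H]1CC[C@@H]2C(=O)C(Cl)(Cl)[C@]2(C)[C@H]1C | intermediate
10 | 3-(tert-butyldimethylsilyloxy)-1,2-dimethylbicyclo[4.2.0]octan-7-one; same relative and absolute configuration as 9 | CC(C)(C)[Si](C)(C)O[C@H]1CC[C@@H]2C(=O)C[C@]2(C)[C@H]1C | intermediate
11 | 3-(tert-butyldimethylsilyloxy)-1,2-dimethylbicyclo[4.2.0]oct-7-en-7-yl trifluoromethanesulfonate; configuration as 9 | CC(C)(C)[Si](C)(C)O[C@H]1CC[C@@H]2C(OS(=O)(=O)C(F)(F)F)=C[C@]2(C)[C@H]1C | intermediate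
12 | methyl (S)-3-bromo-2-methylpropanoate | BrC[C@@H](C)C(=O)OC | starting material
13 | [(S)-3-methoxy-2-methyl-3-oxopropyl]zinc bromide | Br[Zn]C[C@@H](C)C(=O)OC | intermediate (not isolated)
14 | methyl (2R)-4-[3-(tert-butyldimethylsilyloxy)-1,2-dimethylbicyclo[4.2.0]oct-7-en-7-yl]-2-methyl-4-oxobutanoate; ring configuration as 9 | CC(C)(C)[Si](C)(C)O[C@H]1CC[C@@H]2C(C(=O)C[C@@H](C)C(=O)OC)=C[C@]2(C)[C@H]1C | intermediate
15 | pyrrolidine adduct of 14 (8-pyrrolidin-1-yl cyclobutyl ketone; C6/C9 configuration not controlled) | CC(C)(C)[Si](C)(C)O[C@H]1CC[C@@H]2C(C(=O)C[C@@H](C)C(=O)OC)C(N3CCCC3)[C@]2(C)[C@H]1C | intermediate (not isolated)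
16 | ring-opened keto-iminium acetate (C5 bears CH=N+ pyrrolidinium, C10 bears the CH2–CO–CH2–CH(CH3)CO2Me chain; cis) | CC(C)(C)[Si](C)(C)O[C@H]1CC[C@H](CC(=O)C[C@@H](C)C(=O)OC)[C@](C)(C=[N+]2CCCC2)[C@H]1C.CC(=O)[O-] | intermediate (not isolated)
17 | Mannich base (cis-decalone with pyrrolidin-1-yl at C6; C6/C7 configuration not controlled) | CC(C)(C)[Si](C)(C)O[C@H]1CC[C@@H]2CC(=O)C([C@@H](C)C(=O)OC)C(N3CCCC3)[C@]2(C)[C@H]1C | intermediate (not isolated)
18 | methyl (2R)-2-[(4aR,7S,8R,8aR)-7-(tert-butyldimethylsilyloxy)-8,8a-dimethyl-3-oxo-3,4,4a,5,6,7,8,8a-octahydronaphthalen-2-yl]propanoate | CC(C)(C)[Si](C)(C)O[C@H]1CC[C@@H]2CC(=O)C([C@@H](C)C(=O)OC)=C[C@]2(C)[C@H]1C | intermediate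
19 | methyl (2R)-2-[(4aR,7S,8R,8aR)-7-hydroxy-8,8a-dimethyl-3-oxo-3,4,4a,5,6,7,8,8a-octahydronaphthalen-2-yl]propanoate | O[C@H]1CC[C@@H]2CC(=O)C([C@@H](C)C(=O)OC)=C[C@]2(C)[C@H]1C | intermediate
20 | angelic acid, (Z)-2-methylbut-2-enoic acid | C/C=C(/C)C(=O)O | starting material
21 | (Z)-2-methylbut-2-enoic 2,4,6-trichlorobenzoic anhydride | C/C=C(/C)C(=O)OC(=O)c1c(Cl)cc(Cl)cc1Cl | intermediate (not isolated)
22 | CNP0323033.1, methyl (2R)-2-[(4aR,7S,8R,8aR)-8,8a-dimethyl-7-{[(2Z)-2-methylbut-2-enoyl]oxy}-3-oxo-3,4,4a,5,6,7,8,8a-octahydronaphthalen-2-yl]propanoate | C/C=C(/C)C(=O)O[C@H]1CC[C@@H]2CC(=O)C([C@@H](C)C(=O)OC)=C[C@]2(C)[C@H]1C | target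

Total step count: 11. Longest linear sequence: 11 (1 to 22; 3, 7, 12 and 20 enter as commercial materials).

Steps most likely to fail

Step 9. The amine may fail to add to C6 next to the quaternary C5, so that no fragmentation starts, or the cross-conjugated dienamine of 14 may drain material by double-bond migration or oligomerisation. The fallback sets out from 14 and uses known chemistry throughout. Copper-catalysed conjugate borylation (B2pin2, CuCl, Xantphos, NaOtBu, MeOH, THF) should give the β-boryl cyclobutyl ketone F1. Perborate oxidation (NaBO3·4H2O, THF/H2O) should give the 2-hydroxycyclobutyl ketone F2, which should open in the same flask by de Mayo-type retro-aldol cleavage to the keto-aldehyde F3. Piperidine/AcOH in benzene at 80 °C then closes F3 by intramolecular aldol condensation, and the route is rejoined at 18.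

Step 8. Direct coupling without CO insertion may compete with acyl-palladium formation, and the strained enol triflate may decompose before transmetalation. The fallback sets out from 11 and separates the two events. Pd-catalysed thiocarbonylation (CO 1 atm, EtSH, Pd(OAc)2/PPh3, Et3N, DMF, 60 °C) should give the S-ethyl thioester F4. Fukuyama coupling of F4 with the same organozinc 13 (PdCl2(PPh3)2, THF/toluene, rt) then returns to 14.

Step 11. Z to E isomerisation of the angeloyl unit during activation (tiglate formation) or sluggish acylation of the hindered C3 alcohol may occur. The fallback sets out from 19 and builds the Z alkene last. DCC/DMAP esterification with 2-[bis(2,2,2-trifluoroethoxy)phosphoryl]propanoic acid should give the phosphonate ester F5. Still–Gennari olefination of F5 with acetaldehyde (KHMDS, 18-crown-6, THF, −78 °C) then gives 22 directly.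

Further compounds
F1 | step 9 | methyl (2R)-4-[3-(tert-butyldimethylsilyloxy)-1,2-dimethyl-8-(pinacolboryl)bicyclo[4.2.0]octan-7-yl]-2-methyl-4-oxobutanoate | CC(C)(C)[Si](C)(C)O[C@H]1CC[C@@H]2C(C(=O)C[C@@H](C)C(=O)OC)C(B3OC(C)(C)C(C)(C)O3)[C@]2(C)[C@H]1C
F2 | step 9 | methyl (2R)-4-[3-(tert-butyldimethylsilyloxy)-8-hydroxy-1,2-dimethylbicyclo[4.2.0]octan-7-yl]-2-methyl-4-oxobutanoate | CC(C)(C)[Si](C)(C)O[C@H]1CC[C@@H]2C(C(=O)C[C@@H](C)C(=O)OC)C(O)[C@]2(C)[C@H]1C
F3 | step 9 | keto-aldehyde, methyl (2R)-5-[cis-4-(tert-butyldimethylsilyloxy)-2-formyl-2,3-dimethylcyclohexyl]-2-methyl-4-oxopentanoate | CC(C)(C)[Si](C)(C)O[C@H]1CC[C@H](CC(=O)C[C@@H](C)C(=O)OC)[C@](C)(C=O)[C@H]1C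
F4 | step 8 | S-ethyl 3-(tert-butyldimethylsilyloxy)-1,2-dimethylbicyclo[4.2.0]oct-7-ene-7-carbothioate | CC(C)(C)[Si](C)(C)O[C@H]1CC[C@@H]2C(C(=O)SCC)=C[C@]2(C)[C@H]1C
F5 | step 11 | 2-[bis(2,2,2-trifluoroethoxy)phosphoryl]propanoate ester of 19 | CC(C(=O)O[C@H]1CC[C@@H]2CC(=O)C([C@@H](C)C(=O)OC)=C[C@]2(C)[C@H]1C)P(=O)(OCC(F)(F)F)OCC(F)(F)F
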